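**Strategy.** Ring C (C8, C9, C11–C14; ent-kaurane numbering) is cut at C8–C14 and C9–C11. C11–C14 are buta-1,3-diene, and C8=C9 is the double bond of an unsaturated spiro δ-lactone (C7–O–C20–C10) in which C8 also bears C15 as a formyl group. One [4+2] cycloaddition closes ring C, forging the C8–C14 bond, the quaternary centre C8 and C9, cis-fused and on the lactone face opposite C5. The feature exploited is that C8 lies between the C7 and C15 carbonyl carbons. The C12=C13 alkene left behind accepts a C16 vinyl radical to close ring D, and C15 is set last by exo-face reduction.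

Key step: step 9

Remark on numbering: ring A is C1–C5 and C10; the lactone ring is C7, O, C20, C10, C9, C8; ring C is C8, C9, C11–C14; ring D is C8, C14, C13, C16, C15; C6 is the formyl carbon on C5 and C17 the methylene on C16.

Assumption: the (R,S,S) ligand antipode in step 1 is taken to give (3R)-6, by analogy with dialkylzinc additions using this ligand class; if the sense is opposite, the enantiomeric ligand is used.

Step 1
Reactants: 1 4,4-dimethylcyclohex-2-en-1-one; 2 vinylmagnesium bromide
Product: 6 (3R)-3-ethenyl-4,4-dimethyl-2-methylidenecyclohexan-1-one, via magnesium enolate 3 (not isolated), via Mannich base 4 (not isolated), via trimethylammonium iodide 5 (not isolated)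
Conditions: CuBr·SMe2 (5 mol %), (R)-binaphthyl-2,2'-diyl N,N-bis[(S)-1-phenylethyl]phosphoramidite (10 mol %), Et2O, −78 °C; CH2=NMe2+ I−, THF, −78 °C → rt; MeI, rt; aq. NaHCO3, CH2Cl2, rt
Reagents that add atoms: Eschenmoser's salt (N,N-dimethylmethyleneiminium iodide), C=[N+](C)C.[I-]; iodomethane, CI (N-methyl group of 5 only)
Why: Copper-catalysed asymmetric conjugate addition sets C5 by ligand control, the regiodefined enolate is trapped at C10 in a Mannich reaction, and Hofmann-type elimination of the quaternised amine unveils the C10=C20 methylene.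

Step 2
Reactants: 6 (3R)-3-ethenyl-4,4-dimethyl-2-methylidenecyclohexan-1-one
Product: 7 (1S,3R)-3-ethenyl-4,4-dimethyl-2-methylidenecyclohexan-1-ol
Conditions: NaBH4, CeCl3·7H2O, MeOH, −78 °C
Reagents that add atoms: none
Why: Luche 1,2-reduction; hydride adds to C1 by axial attack on the equatorial-vinyl chair or anti to the syn-axial vinyl group of the other chair, so both conformers should give the 1,3-cis alcohol (C1 S).

Step 3
Reactants: 7 (1S,3R)-3-ethenyl-4,4-dimethyl-2-methylidenecyclohexan-1-ol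
Product: 8 (3S,4S,8R)-8-ethenyl-7,7-dimethyl-1-oxaspiro[2.5]octan-4-ol
Conditions: VO(acac)2 (2 mol %), t-BuOOH (decane), CH2Cl2, 0 °C → rt
Reagents that add atoms: tert-butyl hydroperoxide, CC(C)(C)OO
Why: Hydroxyl-directed vanadium-catalysed epoxidation should touch only the allylic C10=C20 alkene, syn to OH, and leave the vinyl group; the C10 configuration made here is erased in step 5.

Step 4
Reactants: 8 (3S,4S,8R)-8-ethenyl-7,7-dimethyl-1-oxaspiro[2.5]octan-4-ol
Product: 9 (3S,4S,8R)-8-ethenyl-7,7-dimethyl-1-oxaspiro[2.5]octan-4-yl acetate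
Conditions: Ac2O, pyridine, DMAP (cat.), CH2Cl2, rt
Reagents that add atoms: acetic anhydride, CC(=O)OC(C)=O
Why: DMAP-catalysed acylation installs the C1 acetate of the target early, which is possible because no later step needs a strong base.

Step 5
Reactants: 9 (3S,4S,8R)-8-ethenyl-7,7-dimethyl-1-oxaspiro[2.5]octan-4-yl acetate; 10 2,2,2-trifluoroethyl acrylate
Product: 12 (6S,7R,11S)-7-ethenyl-8,8-dimethyl-3-oxo-2-oxaspiro[5.5]undecan-11-yl acetate, via hydroxy ester 11 (not isolated)
Conditions: Cp2TiCl2 (0.3 equiv), Zn dust, 2,4,6-collidine·HCl, 10 (5 equiv), THF, rt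
Reagents that add atoms: none
Why: Titanocene-mediated reductive epoxide opening (trivalent titanium formed in situ) gives the tertiary C10 radical, whose Giese addition to the acrylate anti to the cis-disposed C1 acetoxy and C5 vinyl groups sets C10 (S) from either epoxide configuration; the C20 alkoxide then lactonises onto the activated ester.

Step 6
Reactants: 12 (6S,7R,11S)-7-ethenyl-8,8-dimethyl-3-oxo-2-oxaspiro[5.5]undecan-11-yl acetate
Product: 14 (6S,7R,11S)-7-(dimethoxymethyl)-8,8-dimethyl-3-oxo-2-oxaspiro[5.5]undecan-11-yl acetate, via aldehyde 13 (not isolated)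
Conditions: O3, CH2Cl2/MeOH, −78 °C; Me2S, −78 °C → rt; HC(OMe)3, PPTS (cat.), MeOH, rt
Reagents that add atoms: ozone, [O-][O+]=O (carbonyl oxygen of 13 only); trimethyl orthoformate, COC(OC)OC (both methoxy groups of 14)
Why: Ozonolysis with reductive work-up cleaves the only alkene to the C6 aldehyde, and mild acid-catalysed acetalisation masks it without disturbing C5.

Step 7
Reactants: 14 (6S,7R,11S)-7-(dimethoxymethyl)-8,8-dimethyl-3-oxo-2-oxaspiro[5.5]undecan-11-yl acetate
Product: 15 (4E,6S,7R,11S)-7-(dimethoxymethyl)-4-[(dimethylamino)methylidene]-8,8-dimethyl-3-oxo-2-oxaspiro[5.5]undecan-11-yl acetate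
Conditions: t-BuOCH(NMe2)2 (3 equiv), toluene, 90 °C
Reagents that add atoms: Bredereck's reagent (tert-butoxybis(dimethylamino)methane), CC(C)(C)OC(N(C)C)N(C)C
Why: Aminomethylenation of the lactone α-methylene C8 adds C15 under neutral thermal conditions; the less acidic acetate methyl group should be left alone.

Step 8
Reactants: 15 (4E,6S,7R,11S)-7-(dimethoxymethyl)-4-[(dimethylamino)methylidene]-8,8-dimethyl-3-oxo-2-oxaspiro[5.5]undecan-11-yl acetate
Product: 18 (6S,7R,11S)-7-(dimethoxymethyl)-4-formyl-8,8-dimethyl-3-oxo-2-oxaspiro[5.5]undec-4-en-11-yl acetate, via formyl selenide 16 (not isolated), via selenoxide 17 (not isolated)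
Conditions: PhSeCl, CH2Cl2, −78 °C; aq. NaHCO3, 0 °C; mCPBA, CH2Cl2, −78 → 0 °C
Reagents that add atoms: water, O (formyl oxygen of 18); benzeneselenenyl chloride, Cl[Se]c1ccccc1 (selenium of 16 and 17 only); mCPBA, OOC(=O)c1cccc(Cl)c1 (selenoxide oxygen of 17 only)
Why: Electrophilic selenenylation of the enaminone at C8, hydrolysis of the iminium ion to the formyl group and selenoxide syn-elimination toward C9 (the only β-hydrogens) should give the 2-formyl enoate, which is used at once.

Step 9
Reactants: 18 (6S,7R,11S)-7-(dimethoxymethyl)-4-formyl-8,8-dimethyl-3-oxo-2-oxaspiro[5.5]undec-4-en-11-yl acetate; 19 buta-1,3-diene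
Product: 20 (1S,2S,4a'S,6R,8a'S)-6-(dimethoxymethyl)-8a'-formyl-5,5-dimethyl-1'-oxo-4a',5',8',8a'-tetrahydro-1'H,3'H-spiro[cyclohexane-1,4'-isochromen]-2-yl acetate (kaurane numbering 1S,5R,8S,9S,10S)
Conditions: 19 (excess), ZnCl2 (0.3 equiv), CH2Cl2, sealed tube, −20 °C → rt
Reagents that add atoms: none
Why: Zinc chloride chelates the C7 lactone and C15 formyl oxygens of 18 and lowers the LUMO of the C8=C9 bond, which reacts with butadiene in a normal-demand Diels–Alder reaction; the closest known reaction type is the cycloaddition of 2-formyl- and 2-alkoxycarbonyl-cycloalk-2-enones, which gives cis-fused bicycles with an angular carbonyl group. Bond formation is asynchronous, C9–C11 at the β-carbon leading and C8–C14 completing ring C, which is closed as a six-membered carbocycle through a concerted suprafacial [4+2] transition state. Suprafacial addition places C11 and C14 cis, so the configuration of the quaternary centre C8 (S) follows from that of C9 (S). C9 is controlled by the spiro centre C10: the diene should approach the lactone face that carries C1 and avoid the face shielded by C5 with its dimethoxymethyl group and the flanking C4 gem-dimethyl group. The selectivities needed are this facial one and periselectivity over hetero-Diels–Alder reaction of the O=C15–C8=C9 oxadiene, which needs an electron-rich alkene that butadiene is not; regiochemistry is moot with the symmetrical diene.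

Step 10
Reactants: 20 Diels–Alder adduct (name as in step 9); 21 ethynylmagnesium bromide
Product: 22 (1S,2S,4a'S,6R,8a'S)-6-(dimethoxymethyl)-8a'-(1-hydroxyprop-2-yn-1-yl)-5,5-dimethyl-1'-oxo-4a',5',8',8a'-tetrahydro-1'H,3'H-spiro[cyclohexane-1,4'-isochromen]-2-yl acetate (both C15 epimers)
Conditions: 21 (0.5 M in THF), THF, −78 → −40 °C; H2O
Reagents that add atoms: none
Why: Grignard 1,2-addition to the non-enolisable neopentyl aldehyde, which is far more electrophilic than the lactone or the hindered acetate at low temperature; C15 is not controlled here and is reset in steps 12 and 13.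

Step 11
Reactants: 22 propargylic alcohols (name as in step 10)
Product: 24 (1S,5R,8S,9S,10S,13R,15RS)-1-acetoxy-15-hydroxy-6,6-dimethoxy-6,7-secokaur-16-en-7,20-olide, via vinylstannane 23 (not isolated)
Conditions: Bu3SnH, AIBN (cat.), benzene (0.01 M), 80 °C; then PPTS, CH2Cl2, rt
Reagents that add atoms: tributyltin hydride, CCCC[SnH](CCCC)CCCC (tin of 23 only)
Why: Enyne radical cyclisation: stannyl radical addition to the terminal alkyne gives the C16 vinyl radical, 5-exo-trig closure onto C13 of the cyclohexene forms ring D (the bridge fixes C13 as R), and protodestannylation leaves the C16=C17 methylene.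

Step 12
Reactants: 24 (1S,5R,8S,9S,10S,13R,15RS)-1-acetoxy-15-hydroxy-6,6-dimethoxy-6,7-secokaur-16-en-7,20-olide
Product: 25 (1S,5R,8S,9S,10S,13R)-1-acetoxy-6,6-dimethoxy-15-oxo-6,7-secokaur-16-en-7,20-olide
Conditions: Dess–Martin periodinane, CH2Cl2, 0 °C → rt
Reagents that add atoms: none
Why: Dess–Martin oxidation converts both C15 epimers into the single α-methylene ketone, so the earlier lack of control at C15 is of no consequence.

Step 13
Reactants: 25 (1S,5R,8S,9S,10S,13R)-1-acetoxy-6,6-dimethoxy-15-oxo-6,7-secokaur-16-en-7,20-olide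
Product: 27 (1S,5R,8S,9S,10S,13R,15R)-1-acetoxy-15-hydroxy-6-oxo-6,7-secokaur-16-en-7,20-olide (target CNP0117386.1), via acetal alcohol 26 (not isolated)
Conditions: NaBH4, CeCl3·7H2O, MeOH, −78 °C; then 1 M aq. HCl, THF, 0 °C → rt
Reagents that add atoms: water, O (formyl oxygen of 27)
Why: Luche 1,2-reduction should deliver hydride to the exo face of the bicyclo[3.2.1]octenone (the side of the C14 bridge, away from the axial C11–H of the three-carbon bridge) and so set C15 (R); the acidic work-up hydrolyses the dimethyl acetal to the C6 aldehyde.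

**Compound list**

1 | 4,4-dimethylcyclohex-2-en-1-one | CC1(C)CCC(=O)C=C1 | starting material
2 | vinylmagnesium bromide | C=C[Mg]Br | starting material
3 | bromomagnesium C1=C10 enolate of (3R)-3-ethenyl-4,4-dimethylcyclohexanone | C=C[C@H]1C=C(O[Mg]Br)CCC1(C)C | intermediate
4 | (2R,3S)-2-[(dimethylamino)methyl]-3-ethenyl-4,4-dimethylcyclohexan-1-one (2,3-trans Mannich base) | C=C[C@H]1[C@H](CN(C)C)C(=O)CCC1(C)C | intermediate
5 | [(1R,6S)-6-ethenyl-5,5-dimethyl-2-oxocyclohexyl]methyl(trimethyl)azanium iodide | C=C[C@H]1[C@H](C[N+](C)(C)C)C(=O)CCC1(C)C.[I-] | intermediate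
6 | (3R)-3-ethenyl-4,4-dimethyl-2-methylidenecyclohexan-1-one | O=C1CCC(C)(C)[C@@H](C=C)C1=C | intermediate
7 | (1S,3R)-3-ethenyl-4,4-dimethyl-2-methylidenecyclohexan-1-ol | C=C1[C@@H](O)CCC(C)(C)[C@H]1C=C | intermediate
8 | (3S,4S,8R)-8-ethenyl-7,7-dimethyl-1-oxaspiro[2.5]octan-4-ol | O[C@H]1CCC(C)(C)[C@@H](C=C)[C@]12CO2 | intermediate
9 | (3S,4S,8R)-8-ethenyl-7,7-dimethyl-1-oxaspiro[2.5]octan-4-yl acetate | CC(=O)O[C@H]1CCC(C)(C)[C@@H](C=C)[C@]12CO2 | intermediate
10 | 2,2,2-trifluoroethyl acrylate | C=CC(=O)OCC(F)(F)F | starting material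
11 | 2,2,2-trifluoroethyl 3-[(1S,2R,6S)-6-acetoxy-2-ethenyl-1-(hydroxymethyl)-3,3-dimethylcyclohexyl]propanoate | OC[C@@]1(CCC(=O)OCC(F)(F)F)[C@@H](OC(C)=O)CCC(C)(C)[C@H]1C=C | intermediate
12 | (6S,7R,11S)-7-ethenyl-8,8-dimethyl-3-oxo-2-oxaspiro[5.5]undecan-11-yl acetate | O=C1CC[C@]2(CO1)[C@@H](OC(C)=O)CCC(C)(C)[C@H]2C=C | intermediate
13 | (6S,7R,11S)-7-formyl-8,8-dimethyl-3-oxo-2-oxaspiro[5.5]undecan-11-yl acetate | O=C1CC[C@]2(CO1)[C@@H](OC(C)=O)CCC(C)(C)[C@H]2C=O | intermediate
14 | (6S,7R,11S)-7-(dimethoxymethyl)-8,8-dimethyl-3-oxo-2-oxaspiro[5.5]undecan-11-yl acetate | O=C1CC[C@]2(CO1)[C@@H](OC(C)=O)CCC(C)(C)[C@H]2C(OC)OC | intermediate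
15 | (4E,6S,7R,11S)-7-(dimethoxymethyl)-4-[(dimethylamino)methylidene]-8,8-dimethyl-3-oxo-2-oxaspiro[5.5]undecan-11-yl acetate | CN(C)/C=C1\C[C@]2(COC1=O)[C@@H](OC(C)=O)CCC(C)(C)[C@H]2C(OC)OC | intermediate
16 | (6S,7R,11S)-7-(dimethoxymethyl)-4-formyl-8,8-dimethyl-3-oxo-4-(phenylselanyl)-2-oxaspiro[5.5]undecan-11-yl acetate (C4 epimers) | O=CC1([Se]c2ccccc2)C[C@]3(COC1=O)[C@@H](OC(C)=O)CCC(C)(C)[C@H]3C(OC)OC | intermediate
17 | Se-oxide of 16 (C4 and Se epimers) | O=CC1([Se](=O)c2ccccc2)C[C@]3(COC1=O)[C@@H](OC(C)=O)CCC(C)(C)[C@H]3C(OC)OC | intermediate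
18 | (6S,7R,11S)-7-(dimethoxymethyl)-4-formyl-8,8-dimethyl-3-oxo-2-oxaspiro[5.5]undec-4-en-11-yl acetate | O=CC1=C[C@]2(COC1=O)[C@@H](OC(C)=O)CCC(C)(C)[C@H]2C(OC)OC | intermediate
19 | buta-1,3-diene | C=CC=C | starting material
20 | (1S,2S,4a'S,6R,8a'S)-6-(dimethoxymethyl)-8a'-formyl-5,5-dimethyl-1'-oxo-4a',5',8',8a'-tetrahydro-1'H,3'H-spiro[cyclohexane-1,4'-isochromen]-2-yl acetate | O=C[C@]12CC=CC[C@H]1[C@]3(COC2=O)[C@@H](OC(C)=O)CCC(C)(C)[C@H]3C(OC)OC | intermediate
21 | ethynylmagnesium bromide | C#C[Mg]Br | starting material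
22 | 8a'-(1-hydroxyprop-2-yn-1-yl) analogue of 20 (kaurane numbering 1S,5R,8S,9S,10S; both C15 epimers) | C#CC(O)[C@]12CC=CC[C@H]1[C@]3(COC2=O)[C@@H](OC(C)=O)CCC(C)(C)[C@H]3C(OC)OC | intermediate
23 | 17-(tributylstannyl) derivative of 24 (E/Z and C15 mixtures) | CCCC[Sn](CCCC)(CCCC)C=C1[C@@H]2CC[C@@H]3[C@](C2)(C(=O)OC[C@]32[C@@H](OC(C)=O)CCC(C)(C)[C@H]2C(OC)OC)C1O | intermediate
24 | (1S,5R,8S,9S,10S,13R,15RS)-1-acetoxy-15-hydroxy-6,6-dimethoxy-6,7-secokaur-16-en-7,20-olide | C=C1[C@@H]2CC[C@@H]3[C@](C2)(C(=O)OC[C@]32[C@@H](OC(C)=O)CCC(C)(C)[C@H]2C(OC)OC)C1O | intermediate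
25 | (1S,5R,8S,9S,10S,13R)-1-acetoxy-6,6-dimethoxy-15-oxo-6,7-secokaur-16-en-7,20-olide | C=C1[C@@H]2CC[C@@H]3[C@](C2)(C(=O)OC[C@]32[C@@H](OC(C)=O)CCC(C)(C)[C@H]2C(OC)OC)C1=O | intermediate
26 | (1S,5R,8S,9S,10S,13R,15R)-1-acetoxy-15-hydroxy-6,6-dimethoxy-6,7-secokaur-16-en-7,20-olide | C=C1[C@@H]2CC[C@@H]3[C@](C2)(C(=O)OC[C@]32[C@@H](OC(C)=O)CCC(C)(C)[C@H]2C(OC)OC)[C@@H]1O | intermediate
27 | (1S,5R,8S,9S,10S,13R,15R)-1-acetoxy-15-hydroxy-6-oxo-6,7-secokaur-16-en-7,20-olide (CNP0117386.1) | C=C1[C@@H]2CC[C@@H]3[C@](C2)(C(=O)OC[C@]32[C@@H](OC(C)=O)CCC(C)(C)[C@H]2C=O)[C@@H]1O | target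

**Totals.** Total step count: 13. Longest linear sequence: 13 steps (from 1).

**Three steps most likely to fail**

1. Step 9 (key cycloaddition). The cycloaddition may be too slow at the neopentyl β-carbon C9 with an unactivated diene, so that polymerisation or oxadiene cycloaddition of the formyl enoate takes over; facial discrimination may also erode under Lewis acid. The fallback sets out from 18 and uses a more nucleophilic diene without Lewis acid. Thermal cycloaddition with commercial 2-(trimethylsilyloxy)buta-1,3-diene (toluene, 40–60 °C) should give the C12 silyl enol ether adduct F1; the CH2 terminus next to the silyloxy carbon bonds to C9, so C14 still closes ring C onto C8. Fluoride-catalysed exchange with nonafluorobutanesulfonyl fluoride (Bu4NF cat., THF, 0 °C) should give the C12 alkenyl nonaflate F2. Formate reduction (Pd(OAc)2, PPh3, HCO2H, Bu3N, DMF, 60 °C) removes the oxygen and returns to the route at 20.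

2. Step 8 (dienophile generation). The very electrophilic 2-formyl enoate may be hydrated or over-oxidised during the selenoxide sequence. The fallback sets out from 15: hydrolysis of the enaminone on wet silica gel or with dilute aqueous oxalic acid in THF should give the α-(hydroxymethylene) lactone F3. Dehydrogenation of F3 with DDQ (dioxane, rt), a known method for 2-hydroxymethylene ketones, returns to the route at 18, which can be taken straight into step 9.

3. Step 1 (asymmetric conjugate addition). The copper–ligand complex may discriminate poorly between the enone faces of this γ,γ-disubstituted substrate with a vinyl Grignard reagent. The fallback sets out from 7 of insufficient enantiomeric purity and moves the enantiocontrol to the epoxidation. Step 3 is run as a Sharpless kinetic resolution (Ti(OiPr)4, whichever enantiomer of diisopropyl tartrate leads to 8, substoichiometric t-BuOOH, 4 Å molecular sieves, CH2Cl2, −20 °C). With that tartrate the (1S) carbinol is the fast-reacting enantiomer and is epoxidised syn to the hydroxyl group, while the minor enantiomer stays behind as the alcohol and is removed. The route is rejoined at 8; this fallback makes no new compound (F0).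

**Further compounds**

F1 | step 9 | C12 trimethylsilyl enol ether adduct (12-trimethylsilyloxy analogue of 20, C12=C13) | O=C[C@]12CC=C(O[Si](C)(C)C)C[C@H]1[C@]3(COC2=O)[C@@H](OC(C)=O)CCC(C)(C)[C@H]3C(OC)OC
F2 | step 9 | C12 alkenyl nonaflate (12-nonafluorobutanesulfonyloxy analogue of 20) | O=C[C@]12CC=C(OS(=O)(=O)C(F)(F)C(F)(F)C(F)(F)C(F)(F)F)C[C@H]1[C@]3(COC2=O)[C@@H](OC(C)=O)CCC(C)(C)[C@H]3C(OC)OC
F3 | step 8 | (4Z,6S,7R,11S)-7-(dimethoxymethyl)-4-(hydroxymethylidene)-8,8-dimethyl-3-oxo-2-oxaspiro[5.5]undecan-11-yl acetate | O/C=C1/C[C@]2(COC1=O)[C@@H](OC(C)=O)CCC(C)(C)[C@H]2C(OC)OC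
F0 | step 1 | none | none
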